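**Retrosynthetic overview**

1. Ring A carries C1 (CO2H), C2 (2-oxoheptyl), C3 (aryloxy) and two hydroxyls placed meta to each other at C4 and C6. It is therefore the dehydrogenated enol form of a cyclohexane-1,3-dione carboxylate, cut at C1–C2 (Michael) and C5–C6 (Claisen) into dibenzyl malonate and a 3-aryloxypent-3-en-2-one.
2. The enone comes from a Horner–Wadsworth–Emmons reaction between an α-aryloxy ketophosphonate (ring B phenol plus a diazo ketophosphonate, O–H insertion) and dioxolane-protected 3-oxooctanal.
3. Ring B is carried open, as a tert-butyl benzoate with a ketal-masked 2-oxoheptyl arm, made from methyl orsellinate by lateral lithiation and acylation.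
4. Ring order: the ring B arene is bought; the ring A carbocycle closes in the annulation and is aromatised next; the isocoumarin lactone ring closes last, before the benzyl ester is removed.

Key step: step 12

Assumption: N-methoxy-N-methylhexanamide, dimethyl (1-diazo-2-oxopropyl)phosphonate and Me2NCH(Ot-Bu)2 are taken as purchasable; C2 and C3 of ring A are formed as transient racemic centres, which is immaterial for the achiral target. "ArB" below means the ring B aryl group 2-(tert-butoxycarbonyl)-5-methoxy-3-[(2-pentyl-1,3-dioxolan-2-yl)methyl]phenyl.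

**Route**

Step 1
Reactants: 1 methyl orsellinate (methyl 2,4-dihydroxy-6-methylbenzoate)
Product: 2 methyl 2-hydroxy-4-methoxy-6-methylbenzoate
Conditions: MeI (1.1 equiv), K2CO3, acetone, reflux
Reagents that add atoms: iodomethane, CI
Why: The 4-OH is the more acidic, unchelated phenol while the 2-OH is hydrogen-bonded to the ester, so a Williamson methylation with one equivalent of MeI should stop at the 4-methyl ether.

Step 2
Reactants: 2 methyl 2-hydroxy-4-methoxy-6-methylbenzoate
Product: 3 methyl 2-(benzyloxy)-4-methoxy-6-methylbenzoate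
Conditions: BnBr, K2CO3, DMF, 60 °C
Reagents that add atoms: benzyl bromide, BrCc1ccccc1
Why: Forcing Williamson conditions alkylate the chelated phenol, so that no acidic O–H interferes with the later benzylic lithiation.

Step 3
Reactants: 3 methyl 2-(benzyloxy)-4-methoxy-6-methylbenzoate
Product: 4 2-(benzyloxy)-4-methoxy-6-methylbenzoic acid
Conditions: KOH, DMSO–H2O (4:1), 90 °C; then aq. HCl
Reagents that add atoms: potassium hydroxide, [K+].[OH-]
Why: Saponification of the di-ortho-substituted ester needs the poorly solvated hydroxide of aqueous DMSO at elevated temperature, which the benzyl and methyl ethers tolerate.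

Step 4
Reactants: 4 2-(benzyloxy)-4-methoxy-6-methylbenzoic acid
Product: 5 tert-butyl 2-(benzyloxy)-4-methoxy-6-methylbenzoate
Conditions: Me2NCH(Ot-Bu)2 (3 equiv), toluene, 80 °C
Reagents that add atoms: N,N-dimethylformamide di-tert-butyl acetal, CN(C)C(OC(C)(C)C)OC(C)(C)C
Why: The formamide acetal transfers a tert-butyl group to the carboxylate oxygen, so this neutral esterification needs no attack at the hindered carbonyl.

Step 5
Reactants: 5 tert-butyl 2-(benzyloxy)-4-methoxy-6-methylbenzoate; 6 N-methoxy-N-methylhexanamide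
Product: 7 tert-butyl 2-(benzyloxy)-4-methoxy-6-(2-oxoheptyl)benzoate
Conditions: LiN(i-Pr)2 (1.2 equiv), THF, −78 °C; then 6; AcOH, −78 °C → rt
Reagents that add atoms: none
Why: Lateral lithiation of the ortho-toluate methyl group gives a benzylic anion that is acylated by the Weinreb amide, whose chelated tetrahedral adduct prevents over-addition, while the tert-butyl ester suppresses self-condensation.

Step 6
Reactants: 7 tert-butyl 2-(benzyloxy)-4-methoxy-6-(2-oxoheptyl)benzoate
Product: 8 tert-butyl 2-(benzyloxy)-4-methoxy-6-[(2-pentyl-1,3-dioxolan-2-yl)methyl]benzoate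
Conditions: Me3SiOCH2CH2OSiMe3 (2 equiv), Me3SiOTf (5 mol %), CH2Cl2, −78 → −40 °C; then pyridine
Reagents that add atoms: 1,2-bis(trimethylsilyloxy)ethane, C[Si](C)(C)OCCO[Si](C)(C)C
Why: Silyl-triflate-catalysed dioxolanation (Noyori conditions) is aprotic and runs at low temperature, so the unhindered ketone should be ketalised without cleavage of the tert-butyl ester or enol-lactonisation.

Step 7
Reactants: 8 tert-butyl 2-(benzyloxy)-4-methoxy-6-[(2-pentyl-1,3-dioxolan-2-yl)methyl]benzoate
Product: 9 tert-butyl 2-hydroxy-4-methoxy-6-[(2-pentyl-1,3-dioxolan-2-yl)methyl]benzoate (ring B phenol, ArB–OH)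
Conditions: H2 (1 atm), Pd/C, EtOAc, rt
Reagents that add atoms: none
Why: Hydrogenolysis of the benzyl aryl ether over Pd/C is selective, as the tert-butyl ester, the dioxolane and the arene are inert.

Step 8
Reactants: 10 ethyl 3-oxooctanoate
Product: 11 ethyl 2-(2-pentyl-1,3-dioxolan-2-yl)acetate
Conditions: HOCH2CH2OH, TsOH·H2O (cat.), toluene, reflux, Dean–Stark
Reagents that add atoms: ethylene glycol, OCCO
Why: Acid-catalysed ketalisation of the ketone of a β-keto ester with azeotropic removal of water is standard and leaves the ester untouched.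

Step 9
Reactants: 11 ethyl 2-(2-pentyl-1,3-dioxolan-2-yl)acetate
Product: 12 2-(2-pentyl-1,3-dioxolan-2-yl)acetaldehyde
Conditions: i-Bu2AlH (1.1 equiv), CH2Cl2, −78 °C; then MeOH, aq. KNaC4H4O6
Reagents that add atoms: none
Why: Partial ester reduction with one equivalent of i-Bu2AlH at −78 °C stops at the aluminium hemiacetal, which is stabilised by the β-dioxolane oxygen and releases the aldehyde on work-up.

Step 10
Reactants: 9 ring B phenol ArB–OH; 13 dimethyl (1-diazo-2-oxopropyl)phosphonate
Product: 14 dimethyl [1-(ArB-oxy)-2-oxopropyl]phosphonate (racemic)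
Conditions: Rh2(OAc)4 (2 mol %), toluene, 80 °C, slow addition of 13
Reagents that add atoms: none
Why: Rh2(OAc)4 converts the diazo ketophosphonate into a rhodium carbenoid that undergoes O–H insertion with the phenol, forming the aryl–O–C(sp3) bond without base; the new centre is racemic and is destroyed in step 11.

Step 11
Reactants: 14 dimethyl [1-(ArB-oxy)-2-oxopropyl]phosphonate; 12 2-(2-pentyl-1,3-dioxolan-2-yl)acetaldehyde
Product: 15 3-(ArB-oxy)-5-(2-pentyl-1,3-dioxolan-2-yl)pent-3-en-2-one (E/Z mixture)
Conditions: NaH, THF, 0 °C → rt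
Reagents that add atoms: none
Why: Horner–Wadsworth–Emmons olefination of the stabilised α-aryloxy ketophosphonate anion places the double bond between the aryloxy carbon and the aldehyde carbon without regiochemical ambiguity; the E/Z ratio is irrelevant because both isomers give the same Michael adduct.

Step 12
Reactants: 15 3-(ArB-oxy)-5-(2-pentyl-1,3-dioxolan-2-yl)pent-3-en-2-one; 16 dibenzyl malonate
Product: 18 benzyl ring A cyclohexane-1,3-dione carboxylate (enol form; racemic trans; C1 CO2Bn; C2 dioxolanylmethyl; C3 O-ArB), via open-chain Michael adduct 17 (not isolated)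
Conditions: NaH (1.1 equiv), THF, 0 °C → 65 °C; then AcOH
Reagents that add atoms: none
Why: NaCH(CO2Bn)2 adds to the β-carbon of the α-aryloxy enone (C1–C2), proton transfer gives the methyl ketone enolate, and this attacks one benzyl ester (C5–C6), expelling benzyl oxide, which deprotonates the β-dicarbonyl product and pulls the equilibria forward. The closest known reaction is the Michael–Claisen condensation of malonates with alk-3-en-2-ones to 6-alkyl-2,4-dioxocyclohexanecarboxylates. Ring A closes by a 6-(enolendo)-exo-trig attack on the ester carbonyl. C2 and C3 are set under thermodynamic control, because C3 is epimerisable next to the C4 ketone, so the trans isomer should prevail; both centres are erased in step 13. The step needs regio- and chemoselectivity: only the enone methyl group can reach a malonate ester through a six-membered transition state, and the di-ortho-substituted tert-butyl ester of ring B is inert to the enolates. With one equivalent of base no free alkoxide is present until the product enolate has formed, which limits γ-deprotonation of 15 and opening of its dioxolane.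

Step 13
Reactants: 18 benzyl ring A cyclohexane-1,3-dione carboxylate
Product: 19 benzyl 3-(ArB-oxy)-4,6-dihydroxy-2-[(2-pentyl-1,3-dioxolan-2-yl)methyl]benzoate
Conditions: DDQ (1.1 equiv), 1,4-dioxane, rt → 60 °C
Reagents that add atoms: none
Why: DDQ abstracts hydride from the allylic C2–H of the enolised dione, and loss of the C3 proton with tautomerisation gives the resorcinol; any ring dehydrogenation leads to the same arene, a known way of aromatising 2,4-dioxocyclohexanecarboxylates.

Step 14
Reactants: 19 benzyl 3-(ArB-oxy)-4,6-dihydroxy-2-[(2-pentyl-1,3-dioxolan-2-yl)methyl]benzoate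
Product: 20 2-{[2-(benzyloxycarbonyl)-4,6-dihydroxy... ring A]oxy} keto acid: 2-[6-(benzyloxycarbonyl)-2,4-dihydroxy... ] written plainly, the diaryl ether with ring A as benzyl 4,6-dihydroxy-2-(2-oxoheptyl)benzoate (C3–O) and ring B as 4-methoxy-6-(2-oxoheptyl)benzoic acid (C2–O)
Conditions: TFA–CH2Cl2–H2O (10:10:1), rt
Reagents that add atoms: water, O
Why: Aqueous TFA cleaves the tert-butyl ester by loss of isobutene and hydrolyses both dioxolanes, while the benzyl ester and the diaryl ether survive.

Step 15
Reactants: 20 ring B keto acid with ring A benzyl ester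
Product: 22 benzyl β-collatolate (benzyl ester of the target), via mixed trifluoroacetic anhydride 21 (not isolated)
Conditions: (CF3CO)2O (1.5 equiv), CH2Cl2, 0 °C → rt; then aq. NaHCO3–MeOH
Reagents that add atoms: none
Why: The anhydride activates the only free carboxylic acid, and the enol oxygen of the ring B ketone closes the six-membered enol lactone (isocoumarin) by cyclodehydration; the ring A ketone faces only an unactivated benzyl ester and stays open, and any phenolic trifluoroacetate is cleaved in the bicarbonate work-up.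

Step 16
Reactants: 22 benzyl β-collatolate
Product: 23 β-collatolic acid
Conditions: H2 (1 atm), Pd/C, EtOAc, rt
Reagents that add atoms: none
Why: Hydrogenolysis of the benzyl ester over Pd/C at one atmosphere is much faster than reduction of the aryl-conjugated enol-lactone double bond or the ketone, so brief exposure should release the free acid.

**Compound list**

1 | methyl orsellinate (methyl 2,4-dihydroxy-6-methylbenzoate) | COC(=O)c1c(C)cc(O)cc1O | starting material
2 | methyl 2-hydroxy-4-methoxy-6-methylbenzoate | COC(=O)c1c(C)cc(OC)cc1O | intermediate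
3 | methyl 2-(benzyloxy)-4-methoxy-6-methylbenzoate | COC(=O)c1c(C)cc(OC)cc1OCc1ccccc1 | intermediate
4 | 2-(benzyloxy)-4-methoxy-6-methylbenzoic acid | OC(=O)c1c(C)cc(OC)cc1OCc1ccccc1 | intermediate
5 | tert-butyl 2-(benzyloxy)-4-methoxy-6-methylbenzoate | CC(C)(C)OC(=O)c1c(C)cc(OC)cc1OCc1ccccc1 | intermediate
6 | N-methoxy-N-methylhexanamide | CCCCCC(=O)N(C)OC | starting material
7 | tert-butyl 2-(benzyloxy)-4-methoxy-6-(2-oxoheptyl)benzoate | CCCCCC(=O)Cc1cc(OC)cc(OCc2ccccc2)c1C(=O)OC(C)(C)C | intermediate
8 | tert-butyl 2-(benzyloxy)-4-methoxy-6-[(2-pentyl-1,3-dioxolan-2-yl)methyl]benzoate | CCCCCC1(Cc2cc(OC)cc(OCc3ccccc3)c2C(=O)OC(C)(C)C)OCCO1 | intermediate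
9 | tert-butyl 2-hydroxy-4-methoxy-6-[(2-pentyl-1,3-dioxolan-2-yl)methyl]benzoate (ring B phenol) | CCCCCC1(Cc2cc(OC)cc(O)c2C(=O)OC(C)(C)C)OCCO1 | intermediate
10 | ethyl 3-oxooctanoate | CCCCCC(=O)CC(=O)OCC | starting material
11 | ethyl 2-(2-pentyl-1,3-dioxolan-2-yl)acetate | CCCCCC1(CC(=O)OCC)OCCO1 | intermediate
12 | 2-(2-pentyl-1,3-dioxolan-2-yl)acetaldehyde | CCCCCC1(CC=O)OCCO1 | intermediate
13 | dimethyl (1-diazo-2-oxopropyl)phosphonate | CC(=O)C(=[N+]=[N-])P(=O)(OC)OC | starting material
14 | dimethyl [1-(ArB-oxy)-2-oxopropyl]phosphonate (racemic) | CC(=O)C(Oc1cc(OC)cc(CC2(CCCCC)OCCO2)c1C(=O)OC(C)(C)C)P(=O)(OC)OC | intermediate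
15 | 3-(ArB-oxy)-5-(2-pentyl-1,3-dioxolan-2-yl)pent-3-en-2-one (E/Z mixture) | CC(=O)C(Oc1cc(OC)cc(CC2(CCCCC)OCCO2)c1C(=O)OC(C)(C)C)=CCC1(CCCCC)OCCO1 | intermediate
16 | dibenzyl malonate | O=C(CC(=O)OCc1ccccc1)OCc1ccccc1 | starting material
17 | open-chain Michael adduct, dibenzyl 2-[3-(ArB-oxy)-4-oxo-1-(2-pentyl-1,3-dioxolan-2-yl)pentan-2-yl]malonate (diastereomer mixture, not isolated) | CC(=O)C(Oc1cc(OC)cc(CC2(CCCCC)OCCO2)c1C(=O)OC(C)(C)C)C(CC1(CCCCC)OCCO1)C(C(=O)OCc1ccccc1)C(=O)OCc1ccccc1 | intermediate
18 | benzyl 5-(ArB-oxy)-2-hydroxy-4-oxo-6-[(2-pentyl-1,3-dioxolan-2-yl)methyl]cyclohex-1-ene-1-carboxylate (racemic, 5,6-trans; one enantiomer drawn) | OC1=C(C(=O)OCc2ccccc2)[C@@H](CC2(CCCCC)OCCO2)[C@H](Oc2cc(OC)cc(CC3(CCCCC)OCCO3)c2C(=O)OC(C)(C)C)C(=O)C1 | intermediate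
19 | benzyl 3-(ArB-oxy)-4,6-dihydroxy-2-[(2-pentyl-1,3-dioxolan-2-yl)methyl]benzoate | CCCCCC1(Cc2c(Oc3cc(OC)cc(CC4(CCCCC)OCCO4)c3C(=O)OC(C)(C)C)c(O)cc(O)c2C(=O)OCc2ccccc2)OCCO1 | intermediate
20 | 2-{[3-(benzyloxycarbonyl)-4,6-dihydroxy-2-(2-oxoheptyl)phenyl]oxy}... ring B keto acid: 2-[(ring A aryl)oxy]-4-methoxy-6-(2-oxoheptyl)benzoic acid, ring A aryl = 2-(benzyloxycarbonyl)... positions as in SMILES | CCCCCC(=O)Cc1c(Oc2cc(OC)cc(CC(=O)CCCCC)c2C(=O)O)c(O)cc(O)c1C(=O)OCc1ccccc1 | intermediate
21 | mixed trifluoroacetic anhydride of the ring B carboxylic acid of 20 (not isolated) | CCCCCC(=O)Cc1c(Oc2cc(OC)cc(CC(=O)CCCCC)c2C(=O)OC(=O)C(F)(F)F)c(O)cc(O)c1C(=O)OCc1ccccc1 | intermediate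
22 | benzyl β-collatolate: benzyl 4,6-dihydroxy-3-[(6-methoxy-1-oxo-3-pentyl-1H-isochromen-8-yl)oxy]-2-(2-oxoheptyl)benzoate | CCCCCC(=O)Cc1c(Oc2cc(OC)cc3cc(CCCCC)oc(=O)c23)c(O)cc(O)c1C(=O)OCc1ccccc1 | intermediate
23 | β-collatolic acid: 4,6-dihydroxy-3-[(6-methoxy-1-oxo-3-pentyl-1H-isochromen-8-yl)oxy]-2-(2-oxoheptyl)benzoic acid | CCCCCC(=O)Cc1c(Oc2cc(OC)cc3cc(CCCCC)oc(=O)c23)c(O)cc(O)c1C(=O)O | target

**Summary**

Total step count: 16.
Longest linear sequence: 14 steps (steps 1–7, then 10–16); steps 8–9 form the side branch.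

Steps most likely to fail:

1. Step 12 (annulation). What may go wrong: γ-deprotonation of the enone to a dienolate, followed by β-elimination that opens the side-chain dioxolane, or slow and reversible conjugate addition to the donor-substituted, β-branched enone, so that the sequence stalls before ring closure. Fallback: the Michael polarity is inverted, setting out from 12, 16 and 9 and coming back at 17 and then 18. Aldehyde 12 and dibenzyl malonate 16 are condensed in a Knoevenagel reaction (piperidinium acetate, molecular sieves, benzene, rt) to dibenzyl 2-[2-(2-pentyl-1,3-dioxolan-2-yl)ethylidene]malonate F1. Phenol 9 is alkylated with chloroacetone (K2CO3, KI, acetone, reflux) to the aryloxyacetone tert-butyl 4-methoxy-2-(2-oxopropoxy)-6-[(2-pentyl-1,3-dioxolan-2-yl)methyl]benzoate F2. F2 enolises toward its more acidic aryloxy-bearing methylene and should add to the much more electrophilic alkylidene malonate under catalytic DBU in THF, giving the same adduct 17, which is isolated here and closed to 18 with NaH in THF as in step 12.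

2. Step 13 (aromatisation). What may go wrong: incomplete hydride abstraction from the hindered α-aryloxy dione, over-oxidation of the electron-rich resorcinol once formed, or ketal loss caused by the acidic hydroquinone by-product. Fallback: halogenation and dehydrohalogenation in place of hydride abstraction, setting out from 18 and coming back at 19. The enolised dione is brominated with one equivalent of Br2 in DMF at 0 °C to the bromodione F3, drawn as the C5 bromide, the kinetic site between the two ring carbonyls. Warming with Li2CO3 in DMF should bring about loss of HBr, after enol-mediated bromine migration, and tautomerisation to 19. Partial ketal cleavage at this point would be harmless, since step 14 removes the ketals anyway.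

3. Step 10 (O–H insertion). What may go wrong: because the phenol is hindered and hydrogen-bonded to the ortho ester, the rhodium carbenoid may be diverted into Wolff rearrangement, attack on the electron-rich arene, or ylide formation at the dioxolane oxygens. Fallback: a Williamson C–O bond formation in place of the carbenoid, setting out from 9 and coming back at 14. Dimethyl (2-oxopropyl)phosphonate is chlorinated with SO2Cl2 in CH2Cl2 at 0 °C to dimethyl (1-chloro-2-oxopropyl)phosphonate F4. The potassium phenoxide of 9 (K2CO3, KI, acetone, reflux) should displace chloride at the doubly activated carbon in an SN2 reaction, as phenols do with 2-chloroacetoacetates, to give 14, which continues with step 11.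

**Further compounds**

F1 | step 12 | dibenzyl 2-[2-(2-pentyl-1,3-dioxolan-2-yl)ethylidene]malonate | CCCCCC1(CC=C(C(=O)OCc2ccccc2)C(=O)OCc2ccccc2)OCCO1
F2 | step 12 | tert-butyl 4-methoxy-2-(2-oxopropoxy)-6-[(2-pentyl-1,3-dioxolan-2-yl)methyl]benzoate | CC(=O)COc1cc(OC)cc(CC2(CCCCC)OCCO2)c1C(=O)OC(C)(C)C
F3 | step 13 | benzyl 5-(ArB-oxy)-3-bromo-2-hydroxy-4-oxo-6-[(2-pentyl-1,3-dioxolan-2-yl)methyl]cyclohex-1-ene-1-carboxylate (racemic, 5,6-trans, bromide epimers) | OC1=C(C(=O)OCc2ccccc2)[C@@H](CC2(CCCCC)OCCO2)[C@H](Oc2cc(OC)cc(CC3(CCCCC)OCCO3)c2C(=O)OC(C)(C)C)C(=O)C1Br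
F4 | step 10 | dimethyl (1-chloro-2-oxopropyl)phosphonate (racemic) | CC(=O)C(Cl)P(=O)(OC)OC
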